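Everything rests on cutting ring A away from the flavone: the C5 phenol and the C7 methoxy group sit meta to each other on a benzene ring fused to ring C through C4a–C8a, the signature of a ketene/alkoxyalkyne benzannulation. In one operation, photo-Wolff shift of a pyranon-2-yl diazomethyl ketone, (2+2) addition of methoxyacetylene, four-electron opening and six-electron closure onto the one free pyranone CH make C8–C8a, C7–C8, C5–C6 and C4a–C5 and deliver the C5–OH unprotected. The precursor is a 4-pyranone carrying diazoacetyl at C2, hydrogen at C3, prenyl at C5 and a 2,4,5-trimethoxyphenyl ring B at C6; ring B is unmasked last via its quinone.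

Key step: step 7

Remark on the chemistry: the target has no stereocentre and no stereogenic alkene; 4, 6, 15 and 17 each hold one transient sp3 centre, are handled as racemates or tautomer mixtures and lose it later; flavone numbering (ring B primed) is used for 17–20, pyranone numbering for 7–10 and 14–16.

Step 1
Reactants: 1 2',4',5'-trimethoxyacetophenone
Product: 2 1-(2,4,5-trimethoxyphenyl)butane-1,3-dione
Conditions: NaH (2.5 equiv.), EtOAc (5 equiv.), THF, 0 °C → reflux; then 1 M HCl
Reagents that add atoms: ethyl acetate, CCOC(C)=O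
Why: Crossed Claisen condensation of the acetophenone enolate with ethyl acetate, pulled to completion by deprotonation of the β-diketone formed.

Step 2
Reactants: 2 1-(2,4,5-trimethoxyphenyl)butane-1,3-dione; 3 prenyl bromide (1-bromo-3-methylbut-2-ene)
Product: 4 2-(3-methylbut-2-en-1-yl)-1-(2,4,5-trimethoxyphenyl)butane-1,3-dione (racemic; keto–enol mixture)
Conditions: K2CO3 (1.2 equiv.), 3 (1.05 equiv.), acetone, 50 °C
Reagents that add atoms: none
Why: C-alkylation of the stabilised β-diketonate with a primary allylic bromide (SN2), for which K2CO3 in acetone favours carbon over oxygen attack, while the near-stoichiometric halide limits a second alkylation.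

Step 3
Reactants: 4 2-(3-methylbut-2-en-1-yl)-1-(2,4,5-trimethoxyphenyl)butane-1,3-dione; 5 diethyl oxalate
Product: 7 ethyl 5-(3-methylbut-2-en-1-yl)-4-oxo-6-(2,4,5-trimethoxyphenyl)-4H-pyran-2-carboxylate, via triketo ester 6 (not isolated)
Conditions: LiN(iPr)2 (2.3 equiv.), THF, −78 → 0 °C; cannulated into 5 (3 equiv.), THF, −78 °C; AcOH quench; crude 6 in AcOH, 70 °C
Reagents that add atoms: none
Why: Claisen-type γ-acylation of the 1,3-diketone dianion (the terminal CH3 is the only second acidic site, and inverse addition to excess oxalate at −78 °C suppresses double addition) followed by acid-mediated cyclodehydration of the 1,3,5-tricarbonyl array to the 4-pyranone, for which acetic acid should suffice because the keto group next to the ester is strongly activated, while it is too weak an acid to protonate the prenyl alkene.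

Step 4
Reactants: 7 ethyl 5-(3-methylbut-2-en-1-yl)-4-oxo-6-(2,4,5-trimethoxyphenyl)-4H-pyran-2-carboxylate
Product: 8 5-(3-methylbut-2-en-1-yl)-4-oxo-6-(2,4,5-trimethoxyphenyl)-4H-pyran-2-carboxylic acid
Conditions: LiOH·H2O (1.2 equiv.), THF/H2O (3:1), 0 °C; then 1 M HCl to pH 3, 0 °C
Reagents that add atoms: lithium hydroxide, [Li+].[OH-]
Why: Saponification (acyl–oxygen cleavage) of an ester activated by the electron-poor pyranone, run cold with near-stoichiometric hydroxide so that attack at the ester outruns conjugate opening of the ring, the prenyl group and the aryl ethers being inert.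

Step 5
Reactants: 8 5-(3-methylbut-2-en-1-yl)-4-oxo-6-(2,4,5-trimethoxyphenyl)-4H-pyran-2-carboxylic acid
Product: 10 2-diazo-1-[5-(3-methylbut-2-en-1-yl)-4-oxo-6-(2,4,5-trimethoxyphenyl)-4H-pyran-2-yl]ethan-1-one, via mixed anhydride 9 (not isolated)
Conditions: iBuOCOCl (1.1 equiv.), N-methylmorpholine (1.1 equiv.), THF, −15 °C; then CH2N2 (3 equiv.), Et2O, −15 → 0 °C, dark; excess CH2N2 purged with N2
Reagents that add atoms: diazomethane, C=[N+]=[N-]; isobutyl chloroformate, CC(C)COC(Cl)=O (its atoms reach intermediate 9 only)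
Why: Acylation of diazomethane by a mixed carbonic anhydride (first stage of an Arndt–Eistert sequence), which reacts at the more electrophilic pyranoyl carbonyl and avoids the acid chloride and HCl that could add to the prenyl alkene, while low temperature and a small excess limit dipolar addition to the pyranone.

Step 6
Reactants: 11 chloroacetaldehyde dimethyl acetal
Product: 13 methoxyacetylene (methoxyethyne), via sodium methoxyacetylide 12 (not isolated)
Conditions: NaNH2 (3.1 equiv.), NH3(l), −33 °C; NH3 evaporated; sat. aq. NaCl, −70 °C → rt; distilled (b.p. ca. 23 °C) into cold ClCH2CH2Cl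
Reagents that add atoms: none
Why: Twofold base-induced elimination (methanol, then HCl) of the chloroacetal with NaNH2, driven by formation of the sodium acetylide, whose protonation liberates the volatile alkoxyalkyne; this is the standard preparation of alkoxyacetylenes.

Step 7
Reactants: 10 2-diazo-1-[5-(3-methylbut-2-en-1-yl)-4-oxo-6-(2,4,5-trimethoxyphenyl)-4H-pyran-2-yl]ethan-1-one; 13 methoxyacetylene
Product: 18 5-hydroxy-7-methoxy-3-(3-methylbut-2-en-1-yl)-2-(2,4,5-trimethoxyphenyl)-4H-chromen-4-one, via pyranonylketene 14 (not isolated), via methoxycyclobutenone 15 (not isolated), via dienylketene 16 (not isolated), via ring A dienone 17 (not isolated)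
Conditions: 13 (4 equiv.), ClCH2CH2Cl (0.02 M, degassed), blue LEDs (ca. 440 nm), sealed Pyrex tube, 20 °C; then 80 °C
Reagents that add atoms: none
Why: Proposed new method: light absorbed by the diazoketone expels N2 and the pyranon-2-yl group migrates to the carbene carbon (photo-Wolff shift, forming C8–C8a) to give ketene 14, whose carbonyl carbon is attacked by the unsubstituted, nucleophilic carbon of methoxyacetylene so that (2+2) closure (C5–C6 and C7–C8) gives cyclobutenone 15; four-electron conrotatory opening of 15, by light or on warming, gives dienylketene 16, six-electron closure onto pyranone C3 of 10 (C4a–C5) gives dienone 17, and enolization gives phenol 18. The closest known reaction type is the Danheiser benzannulation of aryl, heteroaryl and alkenyl diazomethyl ketones with alkoxyalkynes; new here are a 4-pyranon-2-yl group as the migrating group and the pyranone C2=C3 bond as the terminating two-electron component. Ring A closes by a thermally allowed disrotatory 6π electrocyclization of the dienylketene, made irreversible by tautomerization to the arene. No stereocentre remains in 18, since the sp3 carbons of 15 and 17 are transient and the opening of 15 is reversible, which funnels either alkene geometry of 16 through the isomer that can cyclize. Regioselectivity (OH at C5 meta to OMe at C7) rests on the polarization of the alkoxyalkyne, and site selectivity is secured because C3 of the pyranone in 10 (the future C4a) is the only ring carbon next to the ketene arm that bears hydrogen, the others carrying carbonyl, prenyl and aryl. Selective excitation is sought with 440 nm light, which the diazo n–π* band should absorb and the arylpyranone chromophore should not, and the remote, unactivated prenyl alkene should not compete with the electron-rich alkyne for the ketene.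

Step 8
Reactants: 18 5-hydroxy-7-methoxy-3-(3-methylbut-2-en-1-yl)-2-(2,4,5-trimethoxyphenyl)-4H-chromen-4-one
Product: 19 2-[5-hydroxy-7-methoxy-3-(3-methylbut-2-en-1-yl)-4-oxo-4H-chromen-2-yl]-5-methoxycyclohexa-2,5-diene-1,4-dione
Conditions: (NH4)2Ce(NO3)6 (2.2 equiv.), MeCN/H2O (2:1), 0 °C, 10 min; extracted and used crude
Reagents that add atoms: water, O
Why: Oxidative demethylation of a para-dimethoxyarene by tetravalent cerium (arene radical cation, ipso attack of water, loss of methanol): the trimethoxyphenyl ring is by far the most easily oxidised part, the 2',5' pair gives the para-quinone while the 4'-OMe survives as a vinylogous ester, ring A is deactivated by the chelated C4 carbonyl, and prenyl side chains are routinely carried through this reaction.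

Step 9
Reactants: 19 2-[5-hydroxy-7-methoxy-3-(3-methylbut-2-en-1-yl)-4-oxo-4H-chromen-2-yl]-5-methoxycyclohexa-2,5-diene-1,4-dione
Product: 20 Artoindonesianin Q, 2-(2,5-dihydroxy-4-methoxyphenyl)-5-hydroxy-7-methoxy-3-(3-methylbut-2-en-1-yl)-4H-chromen-4-one
Conditions: Na2S2O4 (5 equiv.), EtOAc/H2O, rt, argon
Reagents that add atoms: none
Why: Two-electron reduction of the quinone to the hydroquinone by dithionite in a two-phase system, a reagent that leaves the chromone, the prenyl alkene and the aryl ethers untouched.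

Compound list
1 | 2',4',5'-trimethoxyacetophenone | CC(=O)c1cc(OC)c(OC)cc1OC | starting material
2 | 1-(2,4,5-trimethoxyphenyl)butane-1,3-dione | CC(=O)CC(=O)c1cc(OC)c(OC)cc1OC | intermediate
3 | prenyl bromide (1-bromo-3-methylbut-2-ene) | CC(C)=CCBr | starting material
4 | 2-(3-methylbut-2-en-1-yl)-1-(2,4,5-trimethoxyphenyl)butane-1,3-dione (racemic) | CC(=O)C(CC=C(C)C)C(=O)c1cc(OC)c(OC)cc1OC | intermediate
5 | diethyl oxalate | CCOC(=O)C(=O)OCC | starting material
6 | ethyl 5-(3-methylbut-2-en-1-yl)-2,4,6-trioxo-6-(2,4,5-trimethoxyphenyl)hexanoate (triketo ester, racemic, not isolated) | CCOC(=O)C(=O)CC(=O)C(CC=C(C)C)C(=O)c1cc(OC)c(OC)cc1OC | intermediate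
7 | ethyl 5-(3-methylbut-2-en-1-yl)-4-oxo-6-(2,4,5-trimethoxyphenyl)-4H-pyran-2-carboxylate | CCOC(=O)c1cc(=O)c(CC=C(C)C)c(-c2cc(OC)c(OC)cc2OC)o1 | intermediate
8 | 5-(3-methylbut-2-en-1-yl)-4-oxo-6-(2,4,5-trimethoxyphenyl)-4H-pyran-2-carboxylic acid | OC(=O)c1cc(=O)c(CC=C(C)C)c(-c2cc(OC)c(OC)cc2OC)o1 | intermediate
9 | isobutyl carbonic anhydride of acid 8 (mixed anhydride, not isolated) | CC(C)COC(=O)OC(=O)c1cc(=O)c(CC=C(C)C)c(-c2cc(OC)c(OC)cc2OC)o1 | intermediate
10 | 2-diazo-1-[5-(3-methylbut-2-en-1-yl)-4-oxo-6-(2,4,5-trimethoxyphenyl)-4H-pyran-2-yl]ethan-1-one | [N-]=[N+]=CC(=O)c1cc(=O)c(CC=C(C)C)c(-c2cc(OC)c(OC)cc2OC)o1 | intermediate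
11 | chloroacetaldehyde dimethyl acetal (2-chloro-1,1-dimethoxyethane) | COC(CCl)OC | starting material
12 | sodium methoxyacetylide (not isolated) | [Na+].[C-]#COC | intermediate
13 | methoxyacetylene (methoxyethyne) | COC#C | intermediate
14 | [5-(3-methylbut-2-en-1-yl)-4-oxo-6-(2,4,5-trimethoxyphenyl)-4H-pyran-2-yl]ketene (not isolated) | O=C=Cc1cc(=O)c(CC=C(C)C)c(-c2cc(OC)c(OC)cc2OC)o1 | intermediate
15 | 3-methoxy-4-[5-(3-methylbut-2-en-1-yl)-4-oxo-6-(2,4,5-trimethoxyphenyl)-4H-pyran-2-yl]cyclobut-2-en-1-one (racemic, not isolated) | COC1=CC(=O)C1c1cc(=O)c(CC=C(C)C)c(-c2cc(OC)c(OC)cc2OC)o1 | intermediate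
16 | 3-methoxy-4-(pyranon-2-yl)buta-1,3-dien-1-one, ketene arm and pyranonyl group cis on the C3=C4 bond (dienylketene, not isolated) | O=C=C/C(OC)=C\c1cc(=O)c(CC=C(C)C)c(-c2cc(OC)c(OC)cc2OC)o1 | intermediate
17 | 7-methoxy-3-(3-methylbut-2-en-1-yl)-2-(2,4,5-trimethoxyphenyl)-4aH-chromene-4,5-dione (keto tautomer of 18, racemic, not isolated) | COC1=CC(=O)C2C(=O)C(CC=C(C)C)=C(c3cc(OC)c(OC)cc3OC)OC2=C1 | intermediate
18 | 5-hydroxy-7-methoxy-3-(3-methylbut-2-en-1-yl)-2-(2,4,5-trimethoxyphenyl)-4H-chromen-4-one | COc1cc(O)c2c(=O)c(CC=C(C)C)c(-c3cc(OC)c(OC)cc3OC)oc2c1 | intermediate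
19 | 2-[5-hydroxy-7-methoxy-3-(3-methylbut-2-en-1-yl)-4-oxo-4H-chromen-2-yl]-5-methoxycyclohexa-2,5-diene-1,4-dione | O=C1C=C(OC)C(=O)C=C1c1oc2cc(OC)cc(O)c2c(=O)c1CC=C(C)C | intermediate
20 | Artoindonesianin Q | COc1cc(O)c2c(=O)c(CC=C(C)C)c(-c3cc(O)c(OC)cc3O)oc2c1 | target

Total step count: 9. Longest linear sequence: 8 steps (steps 1–5 and 7–9); step 6 is a one-step branch.

Steps most likely to fail

Step 7 (proposed new method). The light may be taken up by the arylpyranone instead of the diazo group, the ketene may dimerise or be lost before the volatile alkyne traps it, and the six-electron closure onto the cross-conjugated pyranone may stall at the cyclobutenone stage. The fallback uses known chemistry, a Baker–Venkataraman assembly with ring A preformed; it sets out from 1 and returns to the route at 18. Compound 1 is converted with I2 in pyridine into 1-[2-oxo-2-(2,4,5-trimethoxyphenyl)ethyl]pyridinium iodide F1, which aqueous NaOH cleaves to 2,4,5-trimethoxybenzoic acid F2 (Ortoleva–King degradation, which spares the electron-rich ring from halogenation). Esterification with purchased 2'-hydroxy-4',6'-dimethoxyacetophenone (EDC·HCl, DMAP, CH2Cl2) gives 2-acetyl-3,5-dimethoxyphenyl 2,4,5-trimethoxybenzoate F3. KOH in pyridine at 50 °C moves the aroyl group from oxygen to carbon and gives 1-(2-hydroxy-4,6-dimethoxyphenyl)-3-(2,4,5-trimethoxyphenyl)propane-1,3-dione F4. C-prenylation with 3 (K2CO3, acetone) gives 1-(2-hydroxy-4,6-dimethoxyphenyl)-2-(3-methylbut-2-en-1-yl)-3-(2,4,5-trimethoxyphenyl)propane-1,3-dione F5. NaOAc in AcOH at 100 °C closes ring C to 5,7-dimethoxy-3-(3-methylbut-2-en-1-yl)-2-(2,4,5-trimethoxyphenyl)-4H-chromen-4-one F6. BCl3 in CH2Cl2 at −78 °C then removes only the peri 5-O-methyl group, through chelation to the C4 carbonyl, and gives 18.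

Step 3. Under the acid needed for dehydration the prenyl alkene may be hydrated or may cyclize onto an enol oxygen, and the mild acid that the prenyl group dictates may leave the dehydration incomplete; O-acylation or twofold addition at the oxalate are lesser concerns. The fallback sets out from 2 and returns at 7; the side chain is carried as an acid-stable allyl group and completed after the ring is formed. Compound 2 is C-allylated (allyl bromide, K2CO3, acetone) to 2-allyl-1-(2,4,5-trimethoxyphenyl)butane-1,3-dione F7. Dianion acylation with 5 as in step 3 gives ethyl 5-allyl-2,4,6-trioxo-6-(2,4,5-trimethoxyphenyl)hexanoate F8, which can now be dehydrated with strong acid (HCl, EtOH, reflux) to ethyl 5-allyl-4-oxo-6-(2,4,5-trimethoxyphenyl)-4H-pyran-2-carboxylate F9. Cross-metathesis of F9 with excess 2-methylbut-2-ene (second-generation Grubbs catalyst, CH2Cl2, 40 °C) exchanges the terminal CH2 for CMe2 and gives 7.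

Step 8. One-electron oxidation of the free ring A phenol, or attack on the prenyl alkene, may compete with the oxidative demethylation of ring B, and the electrophilic quinone may decay before it is reduced. The fallback sets out from 18 and returns at 20; ring A is shielded as its acetate before the oxidation. Ac2O, pyridine and DMAP give 5-acetoxy-7-methoxy-3-(3-methylbut-2-en-1-yl)-2-(2,4,5-trimethoxyphenyl)-4H-chromen-4-one F10. (NH4)2Ce(NO3)6 in aqueous MeCN at 0 °C gives 2-[5-acetoxy-7-methoxy-3-(3-methylbut-2-en-1-yl)-4-oxo-4H-chromen-2-yl]-5-methoxycyclohexa-2,5-diene-1,4-dione F11. Na2S2O4 in the work-up reduces it at once to 2-(2,5-dihydroxy-4-methoxyphenyl)-7-methoxy-3-(3-methylbut-2-en-1-yl)-4-oxo-4H-chromen-5-yl acetate F12. K2CO3 in degassed MeOH at 0 °C under argon removes the aryl acetate and gives 20.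

Further compounds
F1 | step 7 | 1-[2-oxo-2-(2,4,5-trimethoxyphenyl)ethyl]pyridinium iodide | COc1cc(OC)c(cc1OC)C(=O)C[n+]1ccccc1.[I-]
F2 | step 7 | 2,4,5-trimethoxybenzoic acid | COc1cc(OC)c(cc1OC)C(O)=O
F3 | step 7 | 2-acetyl-3,5-dimethoxyphenyl 2,4,5-trimethoxybenzoate | CC(=O)c1c(OC)cc(OC)cc1OC(=O)c1cc(OC)c(OC)cc1OC
F4 | step 7 | 1-(2-hydroxy-4,6-dimethoxyphenyl)-3-(2,4,5-trimethoxyphenyl)propane-1,3-dione | COc1cc(O)c(C(=O)CC(=O)c2cc(OC)c(OC)cc2OC)c(OC)c1
F5 | step 7 | 1-(2-hydroxy-4,6-dimethoxyphenyl)-2-(3-methylbut-2-en-1-yl)-3-(2,4,5-trimethoxyphenyl)propane-1,3-dione (racemic) | COc1cc(O)c(C(=O)C(CC=C(C)C)C(=O)c2cc(OC)c(OC)cc2OC)c(OC)c1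
F6 | step 7 | 5,7-dimethoxy-3-(3-methylbut-2-en-1-yl)-2-(2,4,5-trimethoxyphenyl)-4H-chromen-4-one | COc1cc(OC)c2c(=O)c(CC=C(C)C)c(-c3cc(OC)c(OC)cc3OC)oc2c1
F7 | step 3 | 2-allyl-1-(2,4,5-trimethoxyphenyl)butane-1,3-dione (racemic) | CC(=O)C(CC=C)C(=O)c1cc(OC)c(OC)cc1OC
F8 | step 3 | ethyl 5-allyl-2,4,6-trioxo-6-(2,4,5-trimethoxyphenyl)hexanoate (racemic) | CCOC(=O)C(=O)CC(=O)C(CC=C)C(=O)c1cc(OC)c(OC)cc1OC
F9 | step 3 | ethyl 5-allyl-4-oxo-6-(2,4,5-trimethoxyphenyl)-4H-pyran-2-carboxylate | CCOC(=O)c1cc(=O)c(CC=C)c(-c2cc(OC)c(OC)cc2OC)o1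
F10 | step 8 | 5-acetoxy-7-methoxy-3-(3-methylbut-2-en-1-yl)-2-(2,4,5-trimethoxyphenyl)-4H-chromen-4-one | CC(=O)Oc1cc(OC)cc2oc(-c3cc(OC)c(OC)cc3OC)c(CC=C(C)C)c(=O)c12
F11 | step 8 | 2-[5-acetoxy-7-methoxy-3-(3-methylbut-2-en-1-yl)-4-oxo-4H-chromen-2-yl]-5-methoxycyclohexa-2,5-diene-1,4-dione | CC(=O)Oc1cc(OC)cc2oc(C3=CC(=O)C(OC)=CC3=O)c(CC=C(C)C)c(=O)c12
F12 | step 8 | 2-(2,5-dihydroxy-4-methoxyphenyl)-7-methoxy-3-(3-methylbut-2-en-1-yl)-4-oxo-4H-chromen-5-yl acetate | CC(=O)Oc1cc(OC)cc2oc(-c3cc(O)c(OC)cc3O)c(CC=C(C)C)c(=O)c12
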